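the same everywhere: substrate 0.012 M

| charge | reagent in the second phase | remark | time | volume of the second phase over the first |
|---|---|---|---|---|
| winter | 0.0132 M | the very flask that is asked about, followed so far |  |  |
| autumn | 0.020 M | run made earlier |  |  |
| flask | 0.0132 M |  | 2.5 d | 1.0 |

| run | time / h | target / % | substrate / % |
|---|---|---|---|
| winter | 2.50 | 0.3 | 100.1 |
| winter | 6.00 | 0.8 | 100.1 |
| winter | 12.0 | 1.5 | 97.9 |
| winter | 20.0 | 3.8 | 95.4 |
| autumn | 10.0 | 2.4 | 97.2 |
| autumn | 20.0 | 5.7 | 93.1 |
| autumn | 30.0 | 9.9 | 86.6 |
| autumn | 40.0 | 13.7 | 80.2 |

(readings scatter by 0.5 percentage points)

- in the second phase: reagent in the second phase; everything else is in the first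
- charges count per volume of the first phase; a concentration in a rate is the amount of a species over the volume of its own phase; every rate counts per litre of the first phase
- the earlier runs hold the two phases in the same ratio of volumes as the flask asked about

- the target standing at 2.5 d, as a percentage of the substrate charged
- part of the substrate charged that has reacted at 2.5 d

Two questions stand on the asked flask, and one reckoning serves both: the target standing equals c, the substrate reacted, times s, the selectivity. In the autumn run at 20.0 h the readings give 0.826, and in the winter run at 20.0 h they give 0.826, for s, the target standing over the substrate reacted. Read at equal times, s does not shift between these reagent charges, though the winter reading rests on a gap of 4.60%. In the autumn run s falls to 0.692 at 40.0 h, and one more equal factor carries it to 60 h.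

The reckoning leans on the autumn readings, unequally. An error of 0.5 percentage points moves the reckoned target by 1.1 points in the target at 20.0 h, by 0.91 points in the target at 40.0 h, by 0.9 points in the substrate at 20.0 h, by 0.38 points in the substrate at 30.0 h, and by 0.056 points in the substrate at 40.0 h, whose two uses pull opposite ways.

Now the number itself. At 20.0 h the winter c is 0.667 of the autumn c, and the reagent ratio is 0.660, so at equal times c is taken to go with the reagent charge. The autumn c gained 6.4 points between 30.0 h and 40.0 h, and two more such steps carry it to 32.6% at 60 h, which the reagent ratio brings to 21.5% reacted in the asked flask. With s at 0.580, this reckoning gives 12.5% target.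

The forecast gives 11.5% target and 18.5% reacted: “I take values between these, with wide ranges because the mechanism is uncertain”.

The flask gives 13.3% target and 22.1% reacted, so s stands at 0.602.

    substrate + reagent in the reaction phase → target (k = 1.90 M⁻¹ h⁻¹)
    target ⇌ isomer of the product (K = 1.30, k = 0.0350 h⁻¹)
    reagent in the reaction phase ⇌ reagent in the second phase, rate k3*([reagent in the reaction phase] - [reagent in the second phase]/K3) per volume of the first phase (partition coefficient = 1.70, kL = 0.0250 h⁻¹)

The neighbouring flask is the same charge left until 15 h. The autumn c at that time is taken as the mean of 2.80% at 10.0 h and 6.90% at 20.0 h, and the reagent ratio brings it to 3.20% reacted. Its s lies between 0.857 at 10.0 h and 0.826 at 20.0 h, about 0.842, so the reckoning gives 2.69% target. That flask holds 2.59% target with 3.04% reacted, an s of 0.852.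

The earlier runs and the new flask come from a simulation from invented constants; the scatter is artificial.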